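The benzene ring of the indole (C3a, C4, C5, C6, C7, C7a) is taken apart into three alkynes. The feature exploited is that this ring carries bromine only at C4 and C6, meta to each other, with C5 and C7 bare; silicon stands in for both bromines. One ruthenium-catalysed [2+2+2] cycloaddition forms C3a–C7a, C4–C5 and C6–C7 and closes the benzene ring together with the five-membered ring N1–C2–C3–C3a–C7a. Its precursor is an N-tosyl ynamide 1,6-diyne, unsubstituted at the ynamide terminus (future C7) and silyl-capped at the other (future C4); ethynyltrimethylsilane supplies C5 and C6. Dehydrogenation, one-pot tribromination and detosylation complete the route.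

Key step: step 5

Remark: ring atoms carry the numbering of the target indole at every stage, also the alkyne carbons that become them; compounds 1, 2, 5 and 11 are taken as commercial.

Step 1
Reactants: 1 4-(trimethylsilyl)but-3-yn-1-ol; 2 tert-butyl N-tosylcarbamate
Product: 3 tert-butyl N-tosyl-N-[4-(trimethylsilyl)but-3-yn-1-yl]carbamate
Conditions: PPh3, DIAD, THF, 0 °C → rt
Reagents that add atoms: none
Why: Mitsunobu reaction: the Boc-activated sulfonamide N–H is acidic enough to protonate the betaine and can be alkylated only once, so the primary alcohol is displaced cleanly with the silyl-capped alkyne as a bystander.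

Step 2
Reactants: 3 tert-butyl N-tosyl-N-[4-(trimethylsilyl)but-3-yn-1-yl]carbamate
Product: 4 4-methyl-N-[4-(trimethylsilyl)but-3-yn-1-yl]benzenesulfonamide
Conditions: CF3CO2H, CH2Cl2, 0 °C → rt
Reagents that add atoms: none
Why: Acidolysis of the tert-butyl carbamate (Boc cleavage with loss of 2-methylpropene and CO2) frees the sulfonamide N–H, while the tosyl group and the alkynyl–silicon bond withstand trifluoroacetic acid at room temperature.

Step 3
Reactants: 4 4-methyl-N-[4-(trimethylsilyl)but-3-yn-1-yl]benzenesulfonamide; 5 trichloroethylene
Product: 7 N-[(E)-1,2-dichloroethenyl]-4-methyl-N-[4-(trimethylsilyl)but-3-yn-1-yl]benzenesulfonamide, via dichloroacetylene 6 (not isolated)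
Conditions: Cs2CO3 (1.5 equiv), 5 (1.2 equiv), dry DMF, 50 °C
Reagents that add atoms: none
Why: Nucleophilic vinylation by elimination–addition: Cs2CO3 removes HCl from 5 to give dichloroacetylene in dilute solution, the sulfonamide anion adds to it in anti fashion and protonation gives the E-dichloroenamide; water is excluded so that carbonate does not cleave the alkynyl–silicon bond.

Step 4
Reactants: 7 N-[(E)-1,2-dichloroethenyl]-4-methyl-N-[4-(trimethylsilyl)but-3-yn-1-yl]benzenesulfonamide
Product: 10 N-ethynyl-4-methyl-N-[4-(trimethylsilyl)but-3-yn-1-yl]benzenesulfonamide, via chloroynamide 8 (not isolated), via lithium ynamide 9 (not isolated)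
Conditions: PhLi (2.5 equiv), THF, −78 → −40 °C; then H2O, −78 °C → rt
Reagents that add atoms: none
Why: Dehydrochlorination followed by lithium–chlorine exchange: the first equivalent of PhLi converts the dichloroenamide into the chloroynamide, the second exchanges chlorine for lithium, and protonation of the lithium ynamide gives the terminal ynamide directly, so no desilylation is needed that could not tell the two alkyne termini apart.

Step 5
Reactants: 10 N-ethynyl-4-methyl-N-[4-(trimethylsilyl)but-3-yn-1-yl]benzenesulfonamide; 11 ethynyltrimethylsilane
Product: 12 N-tosyl-4,6-bis(trimethylsilyl)indoline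
Conditions: Cp*RuCl(cod) (5 mol %), 11 (5 equiv), ClCH2CH2Cl, argon, 25 → 40 °C, 10 added slowly
Reagents that add atoms: none
Why: The two tethered alkynes of 10 undergo oxidative cyclisation on the Cp*RuCl fragment (divalent ruthenium) to a ruthenacycle that already holds the C3a–C7a bond and the five-membered nitrogen ring; 11 is then inserted, and reductive elimination forms C4–C5 and C6–C7 and releases the arene. The closest known reaction type is the metal-catalysed crossed [2+2+2] cycloaddition of N-sulfonyl ynamide 1,6-diynes with monoalkynes to indolines, combined with the Cp*RuCl(cod)-catalysed coupling of singly substituted 1,6-diynes with terminal alkynes. The pyrroline ring closes by intramolecular alkyne–alkyne oxidative coupling, which makes a five-membered ring fused to the metallacycle, and the benzene ring closes by insertion of the third alkyne followed by reductive elimination. No stereocentre is formed. Two selectivities are needed: crossed coupling instead of self-coupling, which excess 11, slow addition of 10 and the reluctance of this catalyst to trimerise a hindered monoalkyne alone should secure; and the meta placement of silicon, which should follow because 11 is taken up at the unhindered ruthenium–C7 bond with its CH carbon towards the metal and its silyl-bearing carbon bonding to C7, so that silicon ends at C6, away from the Cp* ligand and from the SiMe3-bearing C4, and C5 stays unsubstituted.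

Step 6
Reactants: 12 N-tosyl-4,6-bis(trimethylsilyl)indoline
Product: 13 N-tosyl-4,6-bis(trimethylsilyl)indole
Conditions: DDQ (2 equiv), toluene, reflux
Reagents that add atoms: none
Why: Dehydrogenation with DDQ (hydride abstraction at benzylic C3, then loss of the C2 proton) converts the N-sulfonylindoline into the N-sulfonylindole, which ties the nitrogen lone pair into the pyrrole ring before bromine is introduced; aryl–silicon bonds are inert to the quinone.

Step 7
Reactants: 13 N-tosyl-4,6-bis(trimethylsilyl)indole
Product: 16 N-tosyl-3,4,6-tribromoindole, via 3-bromo-4,6-disilyl indole 14 (not isolated), via 3,6-dibromo-4-silyl indole 15 (not isolated)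
Conditions: Br2 (1.05 equiv), NaHCO3, CH2Cl2, 0 °C, dark; then Br2 (2.5 equiv), 0 °C → reflux
Reagents that add atoms: bromine, BrBr
Why: Electrophilic aromatic substitution in three stages: bromine first substitutes C3 (the most nucleophilic carbon of an N-sulfonylindole), then replaces each SiMe3 group by ipso-bromodesilylation through a β-silyl-stabilised arenium ion that loses Me3SiBr, so bromine enters C4 and C6 only where silicon stood, while C2, C5 and C7 of the sulfonyl-deactivated ring have no such activation and NaHCO3 removes the HBr that could cause protodesilylation.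

Step 8
Reactants: 16 N-tosyl-3,4,6-tribromoindole
Product: 17 3,4,6-tribromo-1H-indole (target)
Conditions: NaOH (2 M aq., 5 equiv), 1,4-dioxane, 50 °C; aqueous work-up
Reagents that add atoms: none
Why: Hydrolytic cleavage of the sulfonamide N–S bond by hydroxide (N-detosylation), made easy because the tribromoindolide is a good leaving group; the three C–Br bonds are not attacked by aqueous base at this temperature.

Compound list
1 | 4-(trimethylsilyl)but-3-yn-1-ol | C[Si](C)(C)C#CCCO | starting material
2 | tert-butyl N-tosylcarbamate (N-Boc-4-methylbenzenesulfonamide) | Cc1ccc(cc1)S(=O)(=O)NC(=O)OC(C)(C)C | starting material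
3 | tert-butyl N-tosyl-N-[4-(trimethylsilyl)but-3-yn-1-yl]carbamate | Cc1ccc(cc1)S(=O)(=O)N(CCC#C[Si](C)(C)C)C(=O)OC(C)(C)C | intermediate
4 | 4-methyl-N-[4-(trimethylsilyl)but-3-yn-1-yl]benzenesulfonamide | Cc1ccc(cc1)S(=O)(=O)NCCC#C[Si](C)(C)C | intermediate
5 | trichloroethylene | ClC=C(Cl)Cl | starting material
6 | dichloroacetylene (not isolated) | ClC#CCl | intermediate
7 | N-[(E)-1,2-dichloroethenyl]-4-methyl-N-[4-(trimethylsilyl)but-3-yn-1-yl]benzenesulfonamide | Cl/C=C(/Cl)N(CCC#C[Si](C)(C)C)S(=O)(=O)c1ccc(C)cc1 | intermediate
8 | N-(chloroethynyl)-4-methyl-N-[4-(trimethylsilyl)but-3-yn-1-yl]benzenesulfonamide (not isolated) | ClC#CN(CCC#C[Si](C)(C)C)S(=O)(=O)c1ccc(C)cc1 | intermediate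
9 | N-(lithioethynyl)-4-methyl-N-[4-(trimethylsilyl)but-3-yn-1-yl]benzenesulfonamide (not isolated) | [Li]C#CN(CCC#C[Si](C)(C)C)S(=O)(=O)c1ccc(C)cc1 | intermediate
10 | N-ethynyl-4-methyl-N-[4-(trimethylsilyl)but-3-yn-1-yl]benzenesulfonamide | C#CN(CCC#C[Si](C)(C)C)S(=O)(=O)c1ccc(C)cc1 | intermediate
11 | ethynyltrimethylsilane | C#C[Si](C)(C)C | starting material
12 | N-tosyl-4,6-bis(trimethylsilyl)indoline | C[Si](C)(C)c1cc([Si](C)(C)C)c2CCN(S(=O)(=O)c3ccc(C)cc3)c2c1 | intermediate
13 | N-tosyl-4,6-bis(trimethylsilyl)-1H-indole | C[Si](C)(C)c1cc([Si](C)(C)C)c2ccn(S(=O)(=O)c3ccc(C)cc3)c2c1 | intermediate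
14 | 3-bromo-N-tosyl-4,6-bis(trimethylsilyl)-1H-indole (not isolated) | C[Si](C)(C)c1cc([Si](C)(C)C)c2c(Br)cn(S(=O)(=O)c3ccc(C)cc3)c2c1 | intermediate
15 | 3,6-dibromo-N-tosyl-4-(trimethylsilyl)-1H-indole (not isolated) | Brc1cc([Si](C)(C)C)c2c(Br)cn(S(=O)(=O)c3ccc(C)cc3)c2c1 | intermediate
16 | N-tosyl-3,4,6-tribromo-1H-indole | Brc1cc(Br)c2c(Br)cn(S(=O)(=O)c3ccc(C)cc3)c2c1 | intermediate
17 | 3,4,6-tribromo-1H-indole | Brc1cc(Br)c2c(Br)c[nH]c2c1 | target

Total step count: 8. Longest linear sequence: 8 steps (1 to 17); the route is fully linear, with 2, 5 and 11 entering as purchased partners.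

Steps most likely to fail

Step 5. The diyne may couple with itself through its terminal ynamide alkyne, the silyl-capped alkyne may enter the metallacycle too slowly, or regiocontrol in the uptake of 11 may erode and give the 4,5-disilyl isomer as well. The fallback sets out from 10 (with 11) and comes back at 12 without any new compound (F0). It replaces the metallacycle pathway by a carbene-driven enyne-metathesis cascade with first-generation Grubbs catalyst RuCl2(=CHPh)(PCy3)2 in CH2Cl2 at 40 °C. The ruthenium alkylidene adds to the terminal ynamide, the vinylcarbene closes the five-membered ring onto the silylalkyne, cross enyne metathesis with 11 extends the chain, and ring-closing metathesis releases the arene. This mode is established for ynamide 1,6-diynes with terminal alkynes, where it favours the 4,6-pattern.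

Step 7. Ipso-substitution may stall at the hindered C4 once bromine sits at C3 and C6 and has deactivated the ring, and forcing conditions may then bring C–H bromination of the benzene ring or protodesilylation. The fallback sets out from 13 and comes back at 16, turning silicon into bromine through boron so that the last halogenation no longer depends on arene nucleophilicity. BBr3 in CH2Cl2 (0 °C → rt) should effect ipso-borodesilylation to 4,6-bis(dibromoboryl)-N-tosylindole F1, which pinacol and Et3N convert into N-tosyl-4,6-bis(pinacolatoboryl)indole F2. CuBr2 in MeOH/H2O at 80 °C should then replace each boryl group by bromine to give 4,6-dibromo-N-tosylindole F3. Br2 in CH2Cl2 at 0 °C brominates C3 and delivers 16.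

Step 6. Hydride abstraction from C3 may be slow, since this position is shielded by the peri SiMe3 group at C4 and the nitrogen is sulfonylated, leaving incomplete conversion or decomposition at the temperature needed. The fallback sets out from 12 and comes back at 13 by a radical route. N-Bromosuccinimide with AIBN in refluxing PhCF3 should brominate the benzylic C3 position to racemic 3-bromo-N-tosyl-4,6-bis(trimethylsilyl)indoline F4. DBU in THF at rt then removes HBr by elimination to give 13.

Further compounds
F0 | step 5 | none | none
F1 | step 7 | 4,6-bis(dibromoboryl)-N-tosyl-1H-indole | BrB(Br)c1cc(B(Br)Br)c2ccn(S(=O)(=O)c3ccc(C)cc3)c2c1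
F2 | step 7 | N-tosyl-4,6-bis(4,4,5,5-tetramethyl-1,3,2-dioxaborolan-2-yl)-1H-indole | CC1(C)OB(OC1(C)C)c1cc(B2OC(C)(C)C(C)(C)O2)c2ccn(S(=O)(=O)c3ccc(C)cc3)c2c1
F3 | step 7 | 4,6-dibromo-N-tosyl-1H-indole | Brc1cc(Br)c2ccn(S(=O)(=O)c3ccc(C)cc3)c2c1
F4 | step 6 | racemic 3-bromo-N-tosyl-4,6-bis(trimethylsilyl)indoline | C[Si](C)(C)c1cc([Si](C)(C)C)c2C(Br)CN(S(=O)(=O)c3ccc(C)cc3)c2c1
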